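**Retrosynthetic overview**
1. The target comes from the 8,9‑diol 24 by two successive O‑acylations: the equatorial 8‑OH with tigloyl chloride 26, then the axial 9‑OH with senecioyl chloride 29.
2. Diol 24 comes from chloro dienone 21 by α‑face syn‑dihydroxylation of C8=C9, β‑face hydrogenation of C1=C10 (cis ring fusion) and E2 unmasking of the isopropenyl group from a tertiary chloride.
3. Ring A of 21 is closed last, by intramolecular aldol condensation of the 1,5‑diketone obtained from Michael union of ring‑B enone 8 (C5 enolate) with α‑silyl pentenone 16.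
4. Enone 8 comes from (−)‑β‑pinene (ozonolysis, methylation, HCl opening of the cyclobutane, dehydrogenation); 16 comes from 1‑bromopropene, Me3SiCl and acetaldehyde.
5. Ring order: ring B first (the six‑membered ring of β‑pinene, which supplies C7), ring A second (aldol).

Assumption: eremophilane numbering is used for descriptors (C2 ketone, C4–CH3, C5 angular CH3, C7 carries the C3 unit, C8/C9 oxygenated, C10 ring‑fusion CH; β = face of the C5 methyl); 1‑bromopropene is the commercial E/Z mixture.

**Route**

Step 1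
Reactants: 1 (−)-β-pinene
Product: 3 (+)-nopinone, via ozonide 2 (not isolated)
Conditions: O3, CH2Cl2, −78 °C; then Me2S, −78 → 20 °C
Reagents that add atoms: ozone [O-][O+]=O
Why: Ozonolysis (cycloaddition to the ozonide, reductive cleavage) removes the exocyclic methylene and leaves both ring stereocentres untouched.

Step 2
Reactants: 3 (+)-nopinone
Product: 5 trans-3-methylnopinone, via lithium enolate 4 (not isolated)
Conditions: LDA, THF, −78 °C; MeI, −78 → 0 °C
Reagents that add atoms: iodomethane CI
Why: Enolate alkylation is regiospecific because the bridgehead cannot enolise, and MeI enters anti to the gem‑dimethyl bridge (this centre is re‑planarised in step 9, so its configuration is not critical).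

Step 3
Reactants: 5 trans-3-methylnopinone
Product: 6 (2R,4R)-4-(2-chloropropan-2-yl)-2-methylcyclohexan-1-one
Conditions: HCl (g), AcOH, 20 → 40 °C
Reagents that add atoms: hydrogen chloride Cl
Why: Acid‑promoted cyclobutane fragmentation α to the protonated ketone relieves strain and gives a tertiary cation trapped by chloride, which keeps the future C7 stereocentre, stores the isopropenyl group as a tertiary chloride, and lets the 2‑methyl centre settle as the cis (diequatorial) epimer.

Step 4
Reactants: 6 (2R,4R)-4-(2-chloropropan-2-yl)-2-methylcyclohexan-1-one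
Product: 8 (4S,6R)-4-(2-chloropropan-2-yl)-6-methylcyclohex-2-en-1-one, via lithium enolate 7 (not isolated)
Conditions: LDA, THF, −78 °C; then PhS(Cl)=N-t-Bu, −78 °C
Reagents that add atoms: none
Why: Kinetic enolisation at the less substituted CH2 followed by Mukaiyama dehydrogenation (α‑sulfinimidoylation and syn‑elimination) gives the enone regiospecifically without forming a stereocentre.

Step 5
Reactants: 9 1-bromoprop-1-ene
Product: 11 trimethyl(prop-1-yn-1-yl)silane, via propynyllithium 10 (not isolated)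
Conditions: n-BuLi (2.2 equiv), THF, −78 °C; Me3SiCl, −78 → 20 °C
Reagents that add atoms: chlorotrimethylsilane C[Si](C)(C)Cl
Why: Dehydrobromination and metalation give propynyllithium, which is silylated at carbon by substitution at silicon.

Step 6
Reactants: 11 trimethyl(prop-1-yn-1-yl)silane
Product: 13 (E)-(1-bromoprop-1-en-1-yl)trimethylsilane, via vinylalane 12 (not isolated)
Conditions: i-Bu2AlH, N-methylpyrrolidine, heptane, 60 °C; then Br2, pyridine, Et2O, −78 °C
Reagents that add atoms: bromine BrBr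
Why: Syn hydroalumination places aluminium on the silyl‑bearing carbon and bromodealumination proceeds with retention, giving the α‑bromovinylsilane.

Step 7
Reactants: 13 (E)-(1-bromoprop-1-en-1-yl)trimethylsilane
Product: 15 (Z)-3-(trimethylsilyl)pent-3-en-2-ol, via vinyl Grignard 14 (not isolated)
Conditions: Mg, THF, 50 °C; CH3CHO, 0 °C; aqueous work-up
Reagents that add atoms: acetaldehyde CC=O
Why: Grignard formation and 1,2‑addition to acetaldehyde retain the olefin geometry, and the racemic carbinol centre is removed in the next step.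

Step 8
Reactants: 15 (Z)-3-(trimethylsilyl)pent-3-en-2-ol
Product: 16 (Z)-3-(trimethylsilyl)pent-3-en-2-one
Conditions: MnO2 (activated, excess), CH2Cl2, 20 °C
Reagents that add atoms: none
Why: Allylic alcohol oxidation gives the α‑silyl enone (a Stork–Ganem‑type annulation reagent) with the β‑methyl trans to the acetyl group.

Step 9
Reactants: 8 (4S,6R)-4-(2-chloropropan-2-yl)-6-methylcyclohex-2-en-1-one; 16 (Z)-3-(trimethylsilyl)pent-3-en-2-one
Product: 18 silyl diketone (4S,6R)-4-(2-chloropropan-2-yl)-6-methyl-6-[4-oxo-3-(trimethylsilyl)pentan-2-yl]cyclohex-2-en-1-one, via lithium dienolate 17 (not isolated)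
Conditions: LDA, THF, −78 °C; 16, −78 → −40 °C; AcOH, −78 °C
Reagents that add atoms: none
Why: Michael addition of the kinetic α′‑dienolate to the α‑silyl enone (silicon stabilises the product enolate, the cold quench prevents a second Michael addition) occurs by axial attack anti to the pseudo‑equatorial C7 substituent, setting C5 with methyl cis to CMe2Cl, and through the compact transition state typical of pentenone annulations, setting the C4 methyl syn to the C5 methyl.

Step 10
Reactants: 18 silyl diketone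
Product: 21 chloro dienone (4S,4aR,6S)-6-(2-chloropropan-2-yl)-4,4a-dimethyl-4,4a,5,6-tetrahydronaphthalen-2(3H)-one, via diketone 19 (not isolated), via aldol 20 (not isolated)
Conditions: TsOH·H2O (0.3 equiv), benzene, 20 °C then 80 °C (Dean–Stark)
Reagents that add atoms: none
Why: After acid protodesilylation the methyl‑ketone enol closes ring A by intramolecular aldol addition to the ring carbonyl, and dehydration to the linear conjugated dienone makes the Robinson‑type closure irreversible without touching C4, C5 or C7.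

Step 11
Reactants: 21 chloro dienone
Product: 22 enone diol (4S,4aR,6S,7R,8S)-6-(2-chloropropan-2-yl)-7,8-dihydroxy-4,4a-dimethyl-4,4a,5,6,7,8-hexahydronaphthalen-2(3H)-one
Conditions: OsO4 (2 mol %), NMO, acetone/H2O 10:1, 0 → 20 °C
Reagents that add atoms: osmium tetroxide (catalytic oxygen carrier) O=[Os](=O)(=O)=O; N-methylmorpholine N-oxide C[N+]1([O-])CCOCC1; water O
Why: Upjohn syn‑dihydroxylation attacks the more electron‑rich γ,δ‑double bond from the α face, anti to the axial C5 methyl and the 7β side chain, which sets C8 and C9 as the 8α,9α‑diol.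

Step 12
Reactants: 22 enone diol
Product: 23 cis-decalone diol (4S,4aR,6S,7R,8S,8aS)-6-(2-chloropropan-2-yl)-7,8-dihydroxy-4,4a-dimethyloctahydronaphthalen-2(1H)-one
Conditions: H2 (1 atm), 5% Pd/C, EtOAc, pyridine (1 vol %), 20 °C
Reagents that add atoms: none
Why: Catalytic hydrogenation of the enone delivers hydrogen to C10 from the β face because the α face is shielded by the pseudo‑axial 9α‑oxygen, giving the cis‑fused decalone, while pyridine suppresses C–O hydrogenolysis and the tertiary chloride is inert.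

Step 13
Reactants: 23 cis-decalone diol
Product: 24 (4S,4aR,6R,7R,8S,8aS)-7,8-dihydroxy-4,4a-dimethyl-6-(prop-1-en-2-yl)octahydronaphthalen-2(1H)-one
Conditions: KOt-Bu (5 equiv), DMSO/THF, 20 °C; aq. NH4Cl
Reagents that add atoms: none
Why: E2 dehydrochlorination with a bulky base takes one of the six methyl protons (Hofmann orientation) and not the hindered ring methine, unveiling the isopropenyl group without affecting any stereocentre (C4 and C10 are not enolisable from C2).

Step 14
Reactants: 25 tiglic acid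
Product: 26 tigloyl chloride
Conditions: (COCl)2, DMF (cat.), CH2Cl2, 0 → 20 °C
Reagents that add atoms: oxalyl chloride O=C(Cl)C(Cl)=O
Why: Acid chloride formation through the Vilsmeier intermediate keeps the E geometry.

Step 15
Reactants: 24 diol; 26 tigloyl chloride
Product: 27 (4S,4aR,6R,7R,8S,8aS)-8-hydroxy-4,4a-dimethyl-7-[(E)-2-methylbut-2-enoyloxy]-6-(prop-1-en-2-yl)octahydronaphthalen-2(1H)-one
Conditions: 26 (1.05 equiv), pyridine, DMAP (5 mol %), CH2Cl2, −20 → 0 °C
Reagents that add atoms: none
Why: Regioselective O‑acylation takes the equatorial 8‑OH, because the 9‑OH is axial, 1,3‑diaxial to C4 and flanked by the ring fusion.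

Step 16
Reactants: 28 3-methylbut-2-enoic acid
Product: 29 3-methylbut-2-enoyl chloride
Conditions: (COCl)2, DMF (cat.), CH2Cl2, 0 → 20 °C
Reagents that add atoms: oxalyl chloride O=C(Cl)C(Cl)=O
Why: Acid chloride formation through the Vilsmeier intermediate.

Step 17
Reactants: 27 mono-tiglate; 29 3-methylbut-2-enoyl chloride
Product: 30 (4S,4aR,6R,7R,8S,8aS)-4,4a-dimethyl-7-[(E)-2-methylbut-2-enoyloxy]-8-(3-methylbut-2-enoyloxy)-6-(prop-1-en-2-yl)octahydronaphthalen-2(1H)-one
Conditions: 29 (3 equiv), pyridine, DMAP (0.3 equiv), CH2Cl2, 40 °C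
Reagents that add atoms: none
Why: DMAP‑catalysed acylation esterifies the remaining hindered axial 9‑OH, and pyridine instead of a trialkylamine avoids vinylketene formation and β,γ‑isomerisation of the senecioate.

**Compound list**

1 | (−)-β-pinene, (1S,5S)-6,6-dimethyl-2-methylidenebicyclo[3.1.1]heptane | CC1(C)[C@H]2CCC(=C)[C@@H]1C2 | starting material
2 | β-pinene ozonide (spiro-1,2,4-trioxolane, epimers at the spiro carbon) | CC1(C)[C@H]2CCC3(OCOO3)[C@@H]1C2 | intermediate
3 | (+)-nopinone, (1R,5S)-6,6-dimethylbicyclo[3.1.1]heptan-2-one | CC1(C)[C@H]2CCC(=O)[C@@H]1C2 | intermediate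
4 | lithium enolate of nopinone (C2=C3) | CC1(C)[C@H]2CC=C(O[Li])[C@@H]1C2 | intermediate
5 | trans-3-methylnopinone, (1R,3S,5S)-3,6,6-trimethylbicyclo[3.1.1]heptan-2-one (3-CH3 anti to the CMe2 bridge) | CC1(C)[C@H]2C[C@H](C)C(=O)[C@@H]1C2 | intermediate
6 | (2R,4R)-4-(2-chloropropan-2-yl)-2-methylcyclohexan-1-one (cis) | CC(C)(Cl)[C@H]1C[C@@H](C)C(=O)CC1 | intermediate
7 | kinetic lithium enolate of 6 (toward the CH2) | CC(C)(Cl)[C@H]1C[C@@H](C)C(O[Li])=CC1 | intermediate
8 | (4S,6R)-4-(2-chloropropan-2-yl)-6-methylcyclohex-2-en-1-one (the 6-epimer is equally usable) | CC(C)(Cl)[C@H]1C[C@@H](C)C(=O)C=C1 | intermediate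
9 | 1-bromoprop-1-ene (E/Z mixture) | CC=CBr | starting material
10 | prop-1-ynyllithium | CC#C[Li] | intermediate
11 | trimethyl(prop-1-yn-1-yl)silane | CC#C[Si](C)(C)C | intermediate
12 | (Z)-diisobutyl[1-(trimethylsilyl)prop-1-en-1-yl]alane | C/C=C(/[Al](CC(C)C)CC(C)C)[Si](C)(C)C | intermediate
13 | (E)-(1-bromoprop-1-en-1-yl)trimethylsilane | C/C=C(/Br)[Si](C)(C)C | intermediate
14 | (Z)-[1-(trimethylsilyl)prop-1-en-1-yl]magnesium bromide | C/C=C(/[Mg]Br)[Si](C)(C)C | intermediate
15 | (Z)-3-(trimethylsilyl)pent-3-en-2-ol (racemic carbinol) | C/C=C(\[Si](C)(C)C)C(C)O | intermediate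
16 | (Z)-3-(trimethylsilyl)pent-3-en-2-one | C/C=C(\[Si](C)(C)C)C(C)=O | intermediate
17 | lithium cross-conjugated dienolate of 8 | CC(C)(Cl)[C@H]1CC(C)=C(O[Li])C=C1 | intermediate
18 | silyl diketone, (4S,6R)-4-(2-chloropropan-2-yl)-6-methyl-6-[4-oxo-3-(trimethylsilyl)pentan-2-yl]cyclohex-2-en-1-one (side-chain CH–CH3 as in 19; C–Si epimers) | CC(C)(Cl)[C@H]1C[C@](C)([C@@H](C)C([Si](C)(C)C)C(C)=O)C(=O)C=C1 | intermediate
19 | (4S,6R)-4-(2-chloropropan-2-yl)-6-methyl-6-[(2S)-4-oxopentan-2-yl]cyclohex-2-en-1-one | CC(C)(Cl)[C@H]1C[C@](C)([C@@H](C)CC(C)=O)C(=O)C=C1 | intermediate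
20 | aldol, 8a-hydroxy-6-(2-chloropropan-2-yl)-4,4a-dimethyl-4,4a,5,6,8,8a-hexahydro... ring-closed β-hydroxy ketone (tertiary carbinol at C10, epimers; C7=C8 double bond retained) | CC(C)(Cl)[C@H]1C[C@@]2(C)C(O)(CC(=O)C[C@@H]2C)C=C1 | intermediate
21 | chloro dienone, (4S,4aR,6S)-6-(2-chloropropan-2-yl)-4,4a-dimethyl-4,4a,5,6-tetrahydronaphthalen-2(3H)-one (4β,5β-dimethyl, 7β-CMe2Cl) | CC(C)(Cl)[C@H]1C[C@@]2(C)C(=CC(=O)C[C@@H]2C)C=C1 | intermediate
22 | enone diol, (4S,4aR,6S,7R,8S)-6-(2-chloropropan-2-yl)-7,8-dihydroxy-4,4a-dimethyl-4,4a,5,6,7,8-hexahydronaphthalen-2(3H)-one (8α,9α-diol) | CC(C)(Cl)[C@H]1C[C@@]2(C)C(=CC(=O)C[C@@H]2C)[C@H](O)[C@@H]1O | intermediate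
23 | cis-decalone diol, (4S,4aR,6S,7R,8S,8aS)-6-(2-chloropropan-2-yl)-7,8-dihydroxy-4,4a-dimethyloctahydronaphthalen-2(1H)-one (10β-H) | CC(C)(Cl)[C@H]1C[C@@]2(C)[C@H](CC(=O)C[C@@H]2C)[C@H](O)[C@@H]1O | intermediate
24 | (4S,4aR,6R,7R,8S,8aS)-7,8-dihydroxy-4,4a-dimethyl-6-(prop-1-en-2-yl)octahydronaphthalen-2(1H)-one | C=C(C)[C@H]1C[C@@]2(C)[C@H](CC(=O)C[C@@H]2C)[C@H](O)[C@@H]1O | intermediate
25 | tiglic acid, (E)-2-methylbut-2-enoic acid | C/C=C(\C)C(=O)O | starting material
26 | tigloyl chloride, (E)-2-methylbut-2-enoyl chloride | C/C=C(\C)C(=O)Cl | intermediate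
27 | mono-tiglate, (4S,4aR,6R,7R,8S,8aS)-8-hydroxy-4,4a-dimethyl-7-[(E)-2-methylbut-2-enoyloxy]-6-(prop-1-en-2-yl)octahydronaphthalen-2(1H)-one | C=C(C)[C@H]1C[C@@]2(C)[C@H](CC(=O)C[C@@H]2C)[C@H](O)[C@@H]1OC(=O)/C(C)=C/C | intermediate
28 | 3-methylbut-2-enoic acid (senecioic acid) | CC(C)=CC(=O)O | starting material
29 | 3-methylbut-2-enoyl chloride (senecioyl chloride) | CC(C)=CC(=O)Cl | intermediate
30 | target, (4S,4aR,6R,7R,8S,8aS)-4,4a-dimethyl-7-[(E)-2-methylbut-2-enoyloxy]-8-(3-methylbut-2-enoyloxy)-6-(prop-1-en-2-yl)octahydronaphthalen-2(1H)-one (8α-tigloyloxy-9α-senecioyloxy-4β,5β-dimethyl-7β-isopropenyl-10βH-decal-2-one) | C=C(C)[C@H]1C[C@@]2(C)[C@H](CC(=O)C[C@@H]2C)[C@H](OC(=O)C=C(C)C)[C@@H]1OC(=O)/C(C)=C/C | target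

**Totals and risks**

Total step count: 17. Longest linear sequence: 11 steps (1–4, 9–13, 15, 17; the arm 5–8, 9–13, 15, 17 is equally long).

The three steps most likely to fail:

Step 9 (Michael addition of the cross‑conjugated dienolate). The adduct enolate can add a second time to the ring enone and give a bicyclo[2.2.2]octanone, and the facial selectivity at C5 rests only on axial attack. The fallback lets the pinane skeleton control C5. It sets out from 5, whose only possible enolate (LDA, THF, −78 °C) adds to 16 anti to the gem‑dimethyl bridge to give, after AcOH quench, the tricyclic silyl diketone F1. HCl in AcOH then removes silicon, opens the cyclobutane to the tertiary chloride and closes ring A by aldol condensation to the chloro enone F2. DDQ with HCl in dioxane at 20 °C introduces the 8,9‑double bond, which brings the material back to the route at 21.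

Step 12 (hydrogenation). The cis ring fusion depends on β‑face delivery, and the allylic C9–O bond can be hydrogenolysed. The fallback sets out from 22, which is converted with 2,2‑dimethoxypropane and PPTS into the acetonide F3. Its fused dioxolane blocks the α face more completely and does not hydrogenolyse, so H2 over Pd/C gives the cis‑fused acetonide ketone F4. Aqueous AcOH at 40 °C removes the acetonide and returns to the route at 23.

Step 13 (dehydrochlorination). Some isopropylidene isomer may form, and the free ketone is exposed to strong base. The fallback postpones alkene formation to the end. It sets out from 23, which with AgNO3 in aqueous acetone gives the tertiary carbinol F5. Acylation as in steps 15 and 17 (the tertiary hydroxyl does not react) gives the mono‑tiglate carbinol F6 and then the diester carbinol F7. Burgess reagent in benzene at 50 °C dehydrates the tertiary alcohol by syn‑elimination toward the methyl groups and arrives directly at 30.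

**Further compounds**

F1 | step 9 | tricyclic silyl diketone, (1R,5R)-3,6,6-trimethyl-3-[4-oxo-3-(trimethylsilyl)pentan-2-yl]bicyclo[3.1.1]heptan-2-one (side chain anti to the CMe2 bridge, C–Si epimers) | CC1(C)[C@H]2C[C@](C)([C@@H](C)C([Si](C)(C)C)C(C)=O)C(=O)[C@@H]1C2
F2 | step 9 | chloro enone, (4S,4aR,6R)-6-(2-chloropropan-2-yl)-4,4a-dimethyl-4,4a,5,6,7,8-hexahydronaphthalen-2(3H)-one | CC(C)(Cl)[C@H]1C[C@@]2(C)C(=CC(=O)C[C@@H]2C)CC1
F3 | step 12 | acetonide of 22 (8α,9α-O-isopropylidene enone) | CC(C)(Cl)[C@H]1C[C@@]2(C)C(=CC(=O)C[C@@H]2C)[C@@H]3OC(C)(C)O[C@H]13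
F4 | step 12 | acetonide of 23 (cis-fused, 10β-H) | CC(C)(Cl)[C@H]1C[C@@]2(C)[C@H](CC(=O)C[C@@H]2C)[C@@H]3OC(C)(C)O[C@H]13
F5 | step 13 | tertiary carbinol (23 with OH in place of Cl) | CC(C)(O)[C@H]1C[C@@]2(C)[C@H](CC(=O)C[C@@H]2C)[C@H](O)[C@@H]1O
F6 | step 13 | mono-tiglate carbinol (8-O-tiglate of F5) | CC(C)(O)[C@H]1C[C@@]2(C)[C@H](CC(=O)C[C@@H]2C)[C@H](O)[C@@H]1OC(=O)/C(C)=C/C
F7 | step 13 | diester carbinol (8-O-tiglate 9-O-senecioate of F5) | CC(C)(O)[C@H]1C[C@@]2(C)[C@H](CC(=O)C[C@@H]2C)[C@H](OC(=O)C=C(C)C)[C@@H]1OC(=O)/C(C)=C/C
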